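**Plan**

1. Ring C numbering: C1 = ketone, C2 = carbon bearing the isoindolinone, C3 = C–OH, C4 = CH, C5 = C–CH3, C6 = C(prenyl)2. Ring C is a cyclohexa-2,4-dienone. C1 is sigma-bonded to the fully substituted C6 and also linked to it through the C2=C3–C4=C5 diene, so ring C is the valence isomer of the dienylketene O=C1=C2–C3=C4–C5=C6. Two equal prenyl groups on C6 mean that the closure makes no stereocentre and cannot run on to a phenol.
2. Retrosynthetic cuts, in order: O–Si; C1–C6 (6π); behind it a temporary C1–C4 bond (4π), giving a 4-alkenylcyclobutenone; C4–C5 (Stille); C1–C2 and C3–C4 together ([2+2] of a siloxyalkyne with chloroketene); alkyne C–O; lactam N–C(=O); C2–CH(N) (acetylide to sulfinyl imine).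
3. Forward order: arene to lactam ring B (fragment A, steps 1–5); diprenyl alkenylstannane (fragment B, steps 6–9); four-membered helper ring (step 10); ring C last (step 11); desilylation (step 12).
4. The shorter vinylketene O=C=CH–C(CH3)=C(prenyl)2 is never set free, because its cis prenyl group would add to it in an intramolecular [2+2] reaction. The alkenyl group is therefore coupled onto the finished four-membered ring.
5. Stereochemistry: the single stereocentre comes from adding ethynylmagnesium bromide to the (S)-tert-butanesulfinyl imine (step 3). It is only carried along afterwards, through neutral steps or with the lactam N-anion as a shield (step 5).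

Key step: step 11

Assumption: the vinylogous acid of ring C equilibrates freely between its enol tautomers, so the drawn tautomer stands for the compound. Prenyl = 3-methylbut-2-en-1-yl and TIPS = triisopropylsilyl.

**Step 1**
Reactants: 1 N,N-diethyl-3-methoxybenzamide
Product: 2 N,N-diethyl-2-formyl-3-methoxybenzamide
Conditions: s-BuLi, TMEDA, THF, −78 °C; DMF, −78 °C to rt; H2O
Reagents that add atoms: N,N-dimethylformamide CN(C)C=O
Why: Directed ortho-metalation, in which the amide and the methoxy group together steer the lithiation to the carbon between them and DMF formylates the aryllithium.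

**Step 2**
Reactants: 2 N,N-diethyl-2-formyl-3-methoxybenzamide; 3 (S)-2-methylpropane-2-sulfinamide
Product: 4 (S,E)-N-tert-butanesulfinyl aldimine of 2
Conditions: Ti(OEt)4 (2 equiv), THF, 50 °C
Reagents that add atoms: none
Why: Lewis-acid-mediated sulfinamide–aldehyde condensation, in which Ti(OEt)4 activates the hindered aldehyde and takes up the water, giving the (E)-imine without touching the sulfur stereocentre.

**Step 3**
Reactants: 4 (S,E)-N-tert-butanesulfinyl aldimine; 5 ethynylmagnesium bromide
Product: 6 (S)-N-[(1R)-1-(2-diethylcarbamoyl-6-methoxyphenyl)prop-2-yn-1-yl]-2-methylpropane-2-sulfinamide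
Conditions: CH2Cl2 (Grignard reagent 0.5 M in THF), −48 °C; H2O at −48 °C
Reagents that add atoms: none
Why: Diastereoselective Grignard 1,2-addition to a tert-butanesulfinyl imine, in which magnesium bound to the sulfinyl oxygen should deliver the alkynyl group through a six-membered chair to the face that gives the (R) carbon from the (S) auxiliary; if the ortho amide overrides this model, the enantiomeric auxiliary restores the required centre.

**Step 4**
Reactants: 6 propargylic sulfinamide
Product: 8 (3R)-3-ethynyl-4-methoxyisoindolin-1-one, via amine hydrochloride 7 (not isolated)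
Conditions: HCl (4 M in dioxane), MeOH, 0 °C to rt; evaporate; Et3N, toluene, 110 °C
Reagents that add atoms: none
Why: Acidic methanolysis of the S–N bond followed by lactamisation, in which the freed primary amine attacks the neighbouring tertiary amide (5-exo-trig acyl substitution, loss of diethylamine) without involving the stereocentre.

**Step 5**
Reactants: 8 (3R)-3-ethynyl-4-methoxyisoindolin-1-one
Product: 11 (3R)-4-methoxy-3-[(triisopropylsilyloxy)ethynyl]isoindolin-1-one, via dilithio acetylide 9 (not isolated), via dilithium ynolate 10 (not isolated)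
Conditions: n-BuLi (2.0 equiv), THF, −78 °C; t-BuOOLi (from t-BuOOH and LiHMDS, THF, −78 °C), −78 to 0 °C; TIPSOTf (1.05 equiv), −78 °C; aq. NaHCO3
Reagents that add atoms: tert-butyl hydroperoxide CC(C)(C)OO; triisopropylsilyl triflate CC(C)[Si](OS(=O)(=O)C(F)(F)F)(C(C)C)C(C)C
Why: Oxidation of a lithium acetylide with lithium tert-butyl peroxide to the ynolate and O-silylation by the bulky silyl triflate (established siloxyalkyne synthesis), with the lactam N-anion lowering the acidity of the adjacent C–H so that the stereocentre should hold.

**Step 6**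
Reactants: 12 ethyl acetoacetate; 13 prenyl bromide (2.3 equiv)
Product: 14 ethyl 2-acetyl-5-methyl-2-(3-methylbut-2-en-1-yl)hex-4-enoate
Conditions: NaH (2.2 equiv), THF/DMF, 0 to 50 °C
Reagents that add atoms: none
Why: Double C-alkylation of a beta-keto ester enolate (acetoacetic ester synthesis) with a soft allylic bromide places both prenyl groups on one carbon.

**Step 7**
Reactants: 14 diprenylated acetoacetate
Product: 15 6-methyl-3-(3-methylbut-2-en-1-yl)hept-5-en-2-one
Conditions: LiCl, H2O, DMSO, 150 °C
Reagents that add atoms: none
Why: Krapcho dealkoxycarbonylation removes the ester under neutral conditions that leave the prenyl double bonds alone and avoid retro-Claisen cleavage.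

**Step 8**
Reactants: 15 diprenylmethyl methyl ketone
Product: 16 6-methyl-3-(3-methylbut-2-en-1-yl)hepta-2,5-dien-2-yl triflate
Conditions: Tf2O, 2,6-di-tert-butyl-4-methylpyridine, CH2Cl2, 0 °C to rt
Reagents that add atoms: triflic anhydride O=S(=O)(OS(=O)(=O)C(F)(F)F)C(F)(F)F
Why: O-triflation of a ketone with Tf2O and a hindered pyridine should give the more substituted enol triflate, as with isopropyl methyl ketone, and no E/Z question arises because the alkene terminus carries two equal groups.

**Step 9**
Reactants: 16 tetrasubstituted enol triflate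
Product: 17 trimethyl[6-methyl-3-(3-methylbut-2-en-1-yl)hepta-2,5-dien-2-yl]stannane
Conditions: (Me3Sn)2, Pd(PPh3)4 (5 mol %), LiCl, THF, 65 °C
Reagents that add atoms: hexamethylditin C[Sn](C)(C)[Sn](C)(C)C
Why: Palladium-catalysed stannylation of an enol triflate with a distannane (Stille-type) is a standard way to reverse the polarity of hindered alkenyl triflates.

**Step 10**
Reactants: 11 siloxyalkyne; 18 chloroacetyl chloride
Product: 20 (3S)-3-[4-chloro-1-oxo-3-(triisopropylsilyloxy)cyclobut-2-en-2-yl]-4-methoxyisoindolin-1-one as a mixture of CHCl epimers, via chloroketene 19 (not isolated)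
Conditions: Et3N, Et2O, 0 °C to rt, slow addition of 18
Reagents that add atoms: none
Why: Ketene–siloxyalkyne [2+2] cycloaddition, in which the nucleophilic alkyne carbon (the one bearing the isoindolinone) bonds to the ketene carbonyl carbon and the oxygen-bearing carbon to CHCl; this fixes the 1,3-oxygen pattern, and the new CHCl centre is lost again in step 11.

**Step 11**
Reactants: 20 4-chlorocyclobutenone; 17 alkenylstannane
Product: 23 (3S)-4-methoxy-3-[4-methyl-6-oxo-5,5-bis(3-methylbut-2-en-1-yl)-2-(triisopropylsilyloxy)cyclohexa-1,3-dien-1-yl]isoindolin-1-one, via 4-alkenylcyclobutenone 21 (not isolated), via inward dienylketene 22 (not isolated)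
Conditions: PdCl2(PhCN)2 (5 mol %), tri(2-furyl)phosphine (10 mol %), CuI (10 mol %), dioxane, 50 °C; then 95 °C
Reagents that add atoms: none
Why: Zerovalent palladium inserts into the allylic, alpha-keto C–Cl bond of 20 and a Stille coupling with 17 puts the tetrasubstituted alkenyl group on the sp3 ring carbon to give 21; the closest known reaction type is the phenol synthesis by cross-coupling of 4-chlorocyclobutenones with alkenylstannanes followed by thermolysis, whose last two steps are also those of the Danheiser benzannulation. On warming, 21 opens in a reversible conrotatory 4π electrocyclic reaction that cuts the C(=O)–CH bond of the four-membered ring; the isomer with the alkenyl group turned outward can only fall back to 21, whereas the inward isomer 22 has ketene and diene terminus within reach. 22 closes ring C in a thermally allowed disrotatory 6π electrocyclisation in which the sp ketene carbon (future C1) bonds to the diprenyl-bearing alkene terminus (future C6), the thermal reverse of the photochemical opening of cyclohexa-2,4-dienones. No new stereocentre arises, because C6 carries two identical prenyl groups and the epimeric CH centre of 20 and 21 becomes the sp2 carbon C4, while the isoindolinone centre is a spectator under these neutral conditions. The step needs periselectivity (6π closure rather than ketene–alkene [2+2] addition or capture by the lactam N–H), which is secured because the ketene is born already conjugated with its diene partner, the prenyl double bonds are five atoms away from it, and the N–H could only form a four-membered ring. It also needs the reaction to stop at the dienone, which the quaternary C6 enforces (no enolisable hydrogen), and the flanking OTIPS and methyl groups shield C4 against a [3,3] shift of a prenyl group.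

**Step 12**
Reactants: 23 TIPS-protected dienone
Product: 24 (3S)-3-[2-hydroxy-4-methyl-6-oxo-5,5-bis(3-methylbut-2-en-1-yl)cyclohexa-1,3-dien-1-yl]-4-methoxyisoindolin-1-one (target)
Conditions: TBAF/AcOH (1:1), THF, 0 °C; pH 6 buffer
Reagents that add atoms: none
Why: Fluoride cleavage of a vinylogous silyl ester is fast at 0 °C, and the acetic acid buffer avoids both a strongly basic medium (retro-Mannich erosion of the stereocentre) and strong acid (addition of the enol to a prenyl group).

**Compound list**

1 | N,N-diethyl-3-methoxybenzamide | CCN(CC)C(=O)c1cccc(OC)c1 | starting material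
2 | N,N-diethyl-2-formyl-3-methoxybenzamide | CCN(CC)C(=O)c1cccc(OC)c1C=O | intermediate
3 | (S)-2-methylpropane-2-sulfinamide | CC(C)(C)[S@](=O)N | starting material
4 | (S,E)-N-[(2-diethylcarbamoyl-6-methoxyphenyl)methylidene]-2-methylpropane-2-sulfinamide | CC(C)(C)[S@](=O)/N=C/c1c(OC)cccc1C(=O)N(CC)CC | intermediate
5 | ethynylmagnesium bromide | C#C[Mg]Br | starting material
6 | (S)-N-[(1R)-1-(2-diethylcarbamoyl-6-methoxyphenyl)prop-2-yn-1-yl]-2-methylpropane-2-sulfinamide | CC(C)(C)[S@](=O)N[C@H](C#C)c1c(OC)cccc1C(=O)N(CC)CC | intermediate
7 | 2-[(1R)-1-aminoprop-2-yn-1-yl]-N,N-diethyl-3-methoxybenzamide hydrochloride | Cl.N[C@H](C#C)c1c(OC)cccc1C(=O)N(CC)CC | intermediate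
8 | (3R)-3-ethynyl-4-methoxyisoindolin-1-one | COc1cccc2c1[C@@H](C#C)NC2=O | intermediate
9 | N,C-dilithio derivative of 8 | [Li+].[Li+].COc1cccc2c1[C@@H](C#[C-])[N-]C2=O | intermediate
10 | dilithium ynolate of the lactam | [Li+].[Li+].COc1cccc2c1[C@@H](C#C[O-])[N-]C2=O | intermediate
11 | (3R)-4-methoxy-3-[(triisopropylsilyloxy)ethynyl]isoindolin-1-one | COc1cccc2c1[C@@H](C#CO[Si](C(C)C)(C(C)C)C(C)C)NC2=O | intermediate
12 | ethyl acetoacetate | CCOC(=O)CC(C)=O | starting material
13 | prenyl bromide (1-bromo-3-methylbut-2-ene) | CC(C)=CCBr | starting material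
14 | ethyl 2-acetyl-5-methyl-2-(3-methylbut-2-en-1-yl)hex-4-enoate | CCOC(=O)C(CC=C(C)C)(CC=C(C)C)C(C)=O | intermediate
15 | 6-methyl-3-(3-methylbut-2-en-1-yl)hept-5-en-2-one | CC(=O)C(CC=C(C)C)CC=C(C)C | intermediate
16 | 6-methyl-3-(3-methylbut-2-en-1-yl)hepta-2,5-dien-2-yl trifluoromethanesulfonate | CC(OS(=O)(=O)C(F)(F)F)=C(CC=C(C)C)CC=C(C)C | intermediate
17 | trimethyl[6-methyl-3-(3-methylbut-2-en-1-yl)hepta-2,5-dien-2-yl]stannane | CC(=C(CC=C(C)C)CC=C(C)C)[Sn](C)(C)C | intermediate
18 | chloroacetyl chloride | ClCC(Cl)=O | starting material
19 | chloroketene | ClC=C=O | intermediate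
20 | (3S)-3-[4-chloro-1-oxo-3-(triisopropylsilyloxy)cyclobut-2-en-2-yl]-4-methoxyisoindolin-1-one, both CHCl epimers | COc1cccc2c1[C@@H](C1=C(O[Si](C(C)C)(C(C)C)C(C)C)C(Cl)C1=O)NC2=O | intermediate
21 | (3S)-4-methoxy-3-{4-[6-methyl-3-(3-methylbut-2-en-1-yl)hepta-2,5-dien-2-yl]-1-oxo-3-(triisopropylsilyloxy)cyclobut-2-en-2-yl}isoindolin-1-one, both ring-CH epimers | COc1cccc2c1[C@@H](C1=C(O[Si](C(C)C)(C(C)C)C(C)C)C(C(C)=C(CC=C(C)C)CC=C(C)C)C1=O)NC2=O | intermediate
22 | dienylketene O=C=C(isoindolinonyl)–C(OTIPS)=CH–C(CH3)=C(prenyl)2, ketene-bearing carbon and alkenyl group cis on the central double bond, (3S) | COc1cccc2c1[C@@H](C(=C=O)/C(O[Si](C(C)C)(C(C)C)C(C)C)=C\C(C)=C(CC=C(C)C)CC=C(C)C)NC2=O | intermediate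
23 | (3S)-4-methoxy-3-[4-methyl-6-oxo-5,5-bis(3-methylbut-2-en-1-yl)-2-(triisopropylsilyloxy)cyclohexa-1,3-dien-1-yl]isoindolin-1-one | COc1cccc2c1[C@@H](C1=C(O[Si](C(C)C)(C(C)C)C(C)C)C=C(C)C(CC=C(C)C)(CC=C(C)C)C1=O)NC2=O | intermediate
24 | (3S)-3-[2-hydroxy-4-methyl-6-oxo-5,5-bis(3-methylbut-2-en-1-yl)cyclohexa-1,3-dien-1-yl]-4-methoxyisoindolin-1-one | COc1cccc2c1[C@@H](C1=C(O)C=C(C)C(CC=C(C)C)(CC=C(C)C)C1=O)NC2=O | target

**Total step count:** 12.
**Longest linear sequence:** 8 steps (1, 2, 3, 4, 5, 10, 11, 12).

**Steps most likely to fail**

**Step 11.**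
- What may go wrong: transmetalation from the tetrasubstituted alkenylstannane may be so slow that the palladium allyl species decays or the chloride is simply reduced. Prolonged heating may also let a prenyl group drift by a [3,3] shift.
- Fallback, from 16 and 11, giving up the cross-coupling on the four-membered ring:
  - 16 is coupled with tributyl(ethoxyethynyl)stannane (Pd(PPh3)4, LiCl, THF, 65 °C) to the ethoxy enyne F1.
  - An excess of F1 is heated with 11 in concentrated toluene solution at about 110 °C.
  - A retro-ene loss of ethene gives the vinylketene F2, which adds to the siloxyalkyne in a [2+2] reaction (Danheiser benzannulation).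
- Return to the route: at 21 in the flask, and from there at 23.
- Cost: part of F2 is lost to the intramolecular [2+2] addition of its cis prenyl group. This is why the cheap partner is used in excess.

**Step 10.**
- What may go wrong: oligomerisation of chloroketene, acylation of the lactam nitrogen under amine conditions, or loss of the silyl group on purification may outrun the cycloaddition.
- Fallback, from 11, using an amine-free and more electrophilic ketene:
  - Dichloroketene F3 is generated from trichloroacetyl chloride and Zn dust in Et2O/DME and adds to 11 to give the 4,4-dichlorocyclobutenone F4.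
  - One chlorine is then removed with one equivalent of Zn in AcOH/EtOH at 0 °C.
- Return to the route: at 20.

**Step 5.**
- What may go wrong: oxidation at the lactam nitrogen, incomplete oxygen transfer to the acetylide, silylation at carbon or nitrogen, or partial racemisation under the strongly basic conditions.
- Fallback, from 8, introducing the oxygen through electrophilic alkynyl iodine chemistry instead of a peroxide:
  - PhI(OH)OTs converts 8 into the alkynyl(phenyl)iodonium tosylate F5.
  - Catalytic CuOTf in MeCN collapses it to the alkynyl tosylate F6.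
  - MeLi (attack at sulfur, one further equivalent for the N–H) at −78 °C releases the ynolate.
- Return to the route: at 10, which is silylated to 11 as before.

**Further compounds**

F1 | step 11 | 1-ethoxy-3,7-dimethyl-4-(3-methylbut-2-en-1-yl)octa-3,6-dien-1-yne | CCOC#CC(C)=C(CC=C(C)C)CC=C(C)C
F2 | step 11 | 3,7-dimethyl-4-(3-methylbut-2-en-1-yl)octa-1,3,6-trien-1-one (vinylketene) | O=C=CC(C)=C(CC=C(C)C)CC=C(C)C
F3 | step 10 | dichloroketene | ClC(Cl)=C=O
F4 | step 10 | (3S)-3-[4,4-dichloro-1-oxo-3-(triisopropylsilyloxy)cyclobut-2-en-2-yl]-4-methoxyisoindolin-1-one | COc1cccc2c1[C@@H](C1=C(O[Si](C(C)C)(C(C)C)C(C)C)C(Cl)(Cl)C1=O)NC2=O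
F5 | step 5 | {[(1S)-7-methoxy-3-oxoisoindolin-1-yl]ethynyl}(phenyl)iodonium tosylate | COc1cccc2c1[C@@H](C#C[I+]c1ccccc1)NC2=O.Cc1ccc(cc1)S(=O)(=O)[O-]
F6 | step 5 | [(1R)-7-methoxy-3-oxoisoindolin-1-yl]ethynyl 4-methylbenzenesulfonate | COc1cccc2c1[C@@H](C#COS(=O)(=O)c1ccc(C)cc1)NC2=O
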